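**Plan**
Retrosynthesis: cut C6–C7 (homologation of a C6 ketone), C16=C17 (methylenation), C13–C16 (ring D, acylation of a sulfone-stabilised C13 carbanion), then C13–C14 and C8–C9 together (rings B and C), then C6–C8 (alkenylchromium addition), the diene on C10, and ring A (C1–C10 and C4–C5 by an enantioselective Diels–Alder reaction; C19–O by lactonisation).
Enabling feature: ring C (C8, C9, C11, C12, C13, C14) is a six-membered ring fused to cyclopentane ring B along C8–C9, and C14 is a methylene on quaternary C8. This is the retron of an intramolecular Diels–Alder reaction between a C9=C11–C12=C13 diene on C10 and a C8=C14 vinyl ketone on C5, joined by the tether C10–C5–C6.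
Forward order: ring A, then the 19,20-lactone, the 2β,3β-diol, the diene on C10 and the vinyl ketone on C5; rings B and C close together; ring D, C17 and C7 follow.
Stereochemistry: C5 and C10 from the catalyst-controlled cycloaddition of an (E)-enal; C4 by enolate methylation anti to the C20 arm; C2 and C3 by osmylation of the convex face of lactone-bridged ring A; C8 and C9 from C5 and the endo tether carbonyl in the key step; C13 by bridging; C6 by equilibration.

Key step: step 15

Remark: locants C1–C20 follow gibberellin numbering (ring A: C1–C5, C10; ring B: C5, C6, C8, C9, C10; ring C: C8, C9, C11–C14; ring D: C8, C13–C16); α is the face of C20 and of the lactone bridge, β the opposite face.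
Assumption: the (S)-configured oxazaborolidinium catalyst of step 3 is taken to shield the enal face that leads to the drawn C5/C10 configuration; if the sense were reversed, its mirror image would be used with no other change.

Step 1
Reactants: 1 3-[(tert-butyldimethylsilyl)oxy]propanal; 2 2,2-dimethoxyacetaldehyde
Product: 3 (E)-2-{[(tert-butyldimethylsilyl)oxy]methyl}-4,4-dimethoxybut-2-enal
Conditions: pyrrolidine (cat.), EtCO2H (cat.), toluene, rt to 40 °C
Reagents that add atoms: none
Why: Amine-catalysed crossed aldol condensation (enamine of 1 onto the non-enolisable aldehyde 2, then dehydration) should give the conjugated (E)-enal with CHO and CH(OMe)2 trans, the geometry that later places C20 and C6 cis on ring A.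

Step 2
Reactants: 4 methyl 3-oxopent-4-enoate
Product: 5 methyl (2Z)-3-[(trimethylsilyl)oxy]penta-2,4-dienoate
Conditions: Me3SiCl, Et3N, hexane, rt
Reagents that add atoms: chlorotrimethylsilane, C[Si](C)(C)Cl
Why: O-silylation of the enolised β-keto ester (silyl enol ether formation) gives a 2-silyloxy diene whose ester-bearing terminus is the nucleophilic one.

Step 3
Reactants: 3 (E)-2-{[(tert-butyldimethylsilyl)oxy]methyl}-4,4-dimethoxybut-2-enal; 5 methyl (2Z)-3-[(trimethylsilyl)oxy]penta-2,4-dienoate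
Product: 7 methyl 3-{[(tert-butyldimethylsilyl)oxy]methyl}-2-(dimethoxymethyl)-3-formyl-6-oxocyclohexane-1-carboxylate (ring-A keto ester; CH2OSi cis to CH(OMe)2; C1 epimers), via silyl enol ether cycloadduct 6 (not isolated)
Conditions: oxazaborolidinium catalyst made from (S)-α,α-diphenylprolinol, 2-methylphenylboronic acid and HNTf2 (20 mol %), CH2Cl2, −78 to −40 °C; then K2CO3, MeOH, 0 °C
Reagents that add atoms: none
Why: Lewis-acid-catalysed asymmetric Diels–Alder reaction of an α-substituted enal with a 2-silyloxy diene: the silyloxy carbon ends para to the formyl-bearing carbon, suprafacial addition to the (E)-enal makes C20 and C6 cis, and the shielded enal face sets the absolute configuration of C5 and C10 in one event (C4 stays epimerisable).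

Step 4
Reactants: 7 ring-A keto ester
Product: 8 methyl 3-{[(tert-butyldimethylsilyl)oxy]methyl}-2-(dimethoxymethyl)-3-formyl-1-methyl-6-oxocyclohexane-1-carboxylate (CO2Me, CH(OMe)2 and CH2OSi on the α face; methyl and CHO on the β face)
Conditions: MeI, K2CO3, acetone, rt
Reagents that add atoms: iodomethane, CI
Why: C-alkylation of the β-keto ester enolate should occur anti to the C5 substituent and to the axial C20 arm on C10, as in alkylations of 2-carboalkoxycyclohexanones with an axial 1,3-substituent, which places the ester cis to C20 and sets quaternary C4.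

Step 5
Reactants: 8 methylated keto ester
Product: 9 methyl 3-{[(tert-butyldimethylsilyl)oxy]methyl}-2-(dimethoxymethyl)-3-formyl-1-methyl-6-{[(trifluoromethyl)sulfonyl]oxy}cyclohex-5-ene-1-carboxylate (enol triflate at C2=C3)
Conditions: KN(SiMe3)2 added to 8 and N-(5-chloropyridin-2-yl)bis(trifluoromethanesulfonyl)imide, THF, −78 °C
Reagents that add atoms: N-(5-chloropyridin-2-yl)bis(trifluoromethanesulfonyl)imide, O=S(=O)(N(c1ccc(Cl)cn1)S(=O)(=O)C(F)(F)F)C(F)(F)F
Why: The ketone has α-hydrogens only at C2, so enolate O-triflation is regiospecific; the neopentyl aldehyde has no α-hydrogen and the enolate is trapped as it forms.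

Step 6
Reactants: 9 enol triflate
Product: 10 methyl 3-{[(tert-butyldimethylsilyl)oxy]methyl}-2-(dimethoxymethyl)-3-formyl-1-methylcyclohex-5-ene-1-carboxylate (C2=C3 alkene)
Conditions: Pd(OAc)2 (5 mol %), PPh3, HCO2H, Bu3N, DMF, 60 °C
Reagents that add atoms: none
Why: Palladium-catalysed formate reduction of a vinyl triflate (oxidative addition to zerovalent palladium, hydride transfer from formate, reductive elimination) leaves the aldehyde, acetal and silyl ether untouched.

Step 7
Reactants: 10 cyclohexene ester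
Product: 12 9-(dimethoxymethyl)-1-methyl-2-oxo-3-oxabicyclo[3.3.1]non-7-ene-5-carbaldehyde (19,20-lactone of ring A; CH(OMe)2 syn to the lactone bridge), via hydroxy ester 11 (not isolated)
Conditions: Bu4NF, THF, 0 °C to rt
Reagents that add atoms: none
Why: Fluoride desilylation frees the C20 alkoxide, which is cis-1,3 to the C19 ester and should lactonise by intramolecular transesterification faster than it can undergo retro-aldol cleavage; the non-acidic conditions keep the C6 acetal.

Step 8
Reactants: 12 lactone aldehyde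
Product: 13 9-(dimethoxymethyl)-7,8-dihydroxy-1-methyl-2-oxo-3-oxabicyclo[3.3.1]nonane-5-carbaldehyde (cis-diol anti to the lactone bridge, i.e. 2β,3β)
Conditions: OsO4 (2 mol %), 4-methylmorpholine N-oxide, acetone/H2O, rt
Reagents that add atoms: 4-methylmorpholine N-oxide, C[N+]1([O-])CCOCC1; water, O
Why: Catalytic osmium tetroxide syn-dihydroxylation should take place on the convex β face of the bicyclo[3.3.1]nonene, because the lactone bridge covers the α face, setting C2 and C3 together.

Step 9
Reactants: 13 diol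
Product: 14 9-(dimethoxymethyl)-7,8-(isopropylidenedioxy)-1-methyl-2-oxo-3-oxabicyclo[3.3.1]nonane-5-carbaldehyde
Conditions: 2-methoxypropene, pyridinium p-toluenesulfonate (cat.), CH2Cl2, 0 °C
Reagents that add atoms: 2-methoxypropene, COC(C)=C
Why: Kinetic acetonide formation on the cis-1,2-diol protects it for the oxidations and base steps that follow.

Step 10
Reactants: 14 acetonide aldehyde
Product: 15 (2E)-3-[9-(dimethoxymethyl)-7,8-(isopropylidenedioxy)-1-methyl-2-oxo-3-oxabicyclo[3.3.1]non-5-yl]prop-2-enal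
Conditions: Ph3P=CHCHO, toluene, 90 °C
Reagents that add atoms: (triphenylphosphoranylidene)acetaldehyde, O=CC=P(c1ccccc1)(c1ccccc1)c1ccccc1
Why: Wittig reaction of the stabilised ylide with the non-enolisable C9 aldehyde should give the (E)-enal (C9=C11).

Step 11
Reactants: 15 enal
Product: 16 9-(dimethoxymethyl)-7,8-(isopropylidenedioxy)-1-methyl-5-[(1E,3E)-4-(phenylsulfonyl)buta-1,3-dien-1-yl]-3-oxabicyclo[3.3.1]nonan-2-one
Conditions: (EtO)2P(O)CH2SO2Ph, LiCl, 1,8-diazabicyclo[5.4.0]undec-7-ene, MeCN, rt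
Reagents that add atoms: diethyl [(phenylsulfonyl)methyl]phosphonate, CCOP(=O)(CS(=O)(=O)c1ccccc1)OCC
Why: Horner–Wadsworth–Emmons olefination under mild base gives the (E)-vinyl sulfone and so completes the C9=C11–C12=C13 diene with the sulfonyl group on C13.

Step 12
Reactants: 16 dienyl sulfone acetal
Product: 17 7,8-(isopropylidenedioxy)-1-methyl-2-oxo-5-[(1E,3E)-4-(phenylsulfonyl)buta-1,3-dien-1-yl]-3-oxabicyclo[3.3.1]nonane-9-carbaldehyde (C6 aldehyde)
Conditions: pyridinium p-toluenesulfonate, acetone/H2O (9:1), 50 °C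
Reagents that add atoms: water, O
Why: Acetal hydrolysis by transacetalisation in wet acetone frees the C6 aldehyde while the solvent holds the isopropylidene acetal in place; the conditions are too mild to epimerise C5.

Step 13
Reactants: 18 3-bromobut-3-enoic acid
Product: 19 3-bromo-N-methoxy-N-methylbut-3-enamide
Conditions: 1,1'-carbonyldiimidazole, CH2Cl2, 0 °C; then MeNHOMe·HCl, rt
Reagents that add atoms: N,O-dimethylhydroxylamine hydrochloride, CNOC.Cl
Why: Amide formation through the acyl imidazole gives the alkenyl bromide carrying C8, C14, C15 and C16 with C16 as an N-methoxy-N-methylamide.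

Step 14
Reactants: 17 C6 aldehyde; 19 3-bromo-N-methoxy-N-methylbut-3-enamide
Product: 20 4-hydroxy-4-{7,8-(isopropylidenedioxy)-1-methyl-2-oxo-5-[(1E,3E)-4-(phenylsulfonyl)buta-1,3-dien-1-yl]-3-oxabicyclo[3.3.1]non-9-yl}-N-methoxy-N-methyl-3-methylenebutanamide (C6 carbinol epimers)
Conditions: CrCl2 (4 equiv), NiCl2 (2 mol %), DMSO, rt
Reagents that add atoms: none
Why: Nozaki–Hiyama–Kishi coupling (zerovalent nickel inserts into the C–Br bond, transmetalation gives an alkenyl species of trivalent chromium that adds to the aldehyde) forms C6–C8 without base and tolerates lactone, amide, sulfone and acetonide; the carbinol configuration is irrelevant.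

Step 15
Reactants: 20 allylic alcohol
Product: 22 cycloadduct with rings A, B and C (19,20-lactone; 2β,3β-O-isopropylidene; C6 ketone; C11=C12; 13α-phenylsulfonyl; C8 β-CH2C(O)N(OMe)Me; 5β-H and 9β-H), via trienone 21 (not isolated)
Conditions: 1,1,1-triacetoxy-1,1-dihydro-1,2-benziodoxol-3(1H)-one, NaHCO3, CH2Cl2, 0 °C; then toluene, 2,6-di-tert-butyl-4-methylphenol, 80 °C
Reagents that add atoms: none
Why: Oxidation unmasks the 2-substituted vinyl ketone, which undergoes a concerted, asynchronous intramolecular [4+2] cycloaddition with the (E,E)-dienyl sulfone through the tether C10–C5–C6, forming C13–C14 and C8–C9 together; the closest known reaction type is the intramolecular Diels–Alder reaction of 1,6,8-nonatrien-3-ones, which give cis-fused hydrindanones under mild heating. Ring B closes as the five-membered tether ring (C5, C6, C8, C9, C10) through the new C8–C9 bond, and ring C closes as the cyclohexene (C8, C9, C11, C12, C13, C14) of the [4+2] array. The cis B/C junction (H9 and C15 on the same face) follows from the endo placement of the tether carbonyl C6 under the diene, as is general for trienones whose carbonyl lies in the tether. The configuration of quaternary C8 and of C9 relative to ring A is set by C5: in the endo transition state C5 lies gauche to C15 on C8, so only H5 can point at C15, which turns the quaternary C4 outward and puts ring C on the α face. The sulfonyl group occupies the outside position of the diene, and the C13 centre it creates is not needed because it is planarised in step 16. The step needs endo/exo and π-facial selectivity, secured by the tether carbonyl and by the C5 stereocentre, while regiochemistry is fixed by the tether.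

Step 16
Reactants: 22 cycloadduct
Product: 24 ring-D β-keto sulfone (16-oxo-17-nor skeleton with 13α-phenylsulfonyl, C11=C12, C6 ketone, 19,20-lactone and 2β,3β-O-isopropylidene), via lithium hemiaminal alkoxide 23 (not isolated)
Conditions: LiN(SiMe3)2 (1.1 equiv), THF, −78 to −30 °C; aq. NH4Cl
Reagents that add atoms: none
Why: The allylic α-sulfonyl C13–H is the most acidic site, and its carbanion should acylate at the α-carbon in a 5-exo-trig Claisen-type closure onto the N-methoxy-N-methylamide; the carbanion can only close on the face of C15, so either C13 epimer converges on the bridged ketone, and the chelated tetrahedral intermediate blocks retro-Claisen cleavage.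

Step 17
Reactants: 24 β-keto sulfone
Product: 25 11,12-dihydro β-keto sulfone
Conditions: H2 (1 atm), Pd/C, EtOAc, rt
Reagents that add atoms: none
Why: Heterogeneous hydrogenation saturates the only alkene (C11=C12) and creates no stereocentre.

Step 18
Reactants: 25 dihydro β-keto sulfone
Product: 26 6,16-diketone (17-nor; 13-H bridgehead; 19,20-lactone; 2β,3β-O-isopropylidene)
Conditions: SmI2, THF/MeOH, −78 °C
Reagents that add atoms: none
Why: Reductive desulfonylation of an α-sulfonyl ketone by single-electron transfer from divalent samarium cleaves the C13–S bond and the bridgehead centre is protonated with its configuration fixed by the bicycle; the unactivated C6 ketone is not reduced at this temperature.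

Step 19
Reactants: 26 diketone
Product: 27 16-methylene 6-ketone
Conditions: Zn, CH2Br2, TiCl4, THF/CH2Cl2, 0 °C to rt
Reagents that add atoms: dibromomethane, BrCBr
Why: Takai–Lombardo methylenation with the non-basic titanium–zinc carbenoid should convert the accessible ring-D ketone only, because the C6 ketone is flanked by quaternary C8 and by C5 between two quaternary carbons, and it cannot epimerise C5.

Step 20
Reactants: 27 methylene ketone
Product: 28 spiro-oxirane at C6 (C7 methylene on the β face, oxygen on the α face)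
Conditions: Me3SI, KN(SiMe3)2, THF, −10 °C to rt
Reagents that add atoms: trimethylsulfonium iodide, C[S+](C)C.[I-]
Why: Corey–Chaykovsky epoxidation with the small, weakly basic dimethylsulfonium methylide should add to the hindered ketone from the β face (H5 side) without enolising C5 and so brings in C7.

Step 21
Reactants: 28 spiro-oxirane
Product: 30 7-aldehyde with 6β-formyl (H6 α), via 6-epimeric aldehyde 29 (not isolated)
Conditions: BF3·OEt2 (0.3 equiv), CH2Cl2, −78 °C; then 1,8-diazabicyclo[5.4.0]undec-7-ene, rt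
Reagents that add atoms: none
Why: Meinwald rearrangement (epoxide opening at the tertiary carbon, 1,2-hydride shift from C7) gives the aldehyde, and base equilibration through the enolate should settle C6 with the formyl group β, trans to the quaternary C4 substituent on C5.

Step 22
Reactants: 30 aldehyde
Product: 31 7-carboxylic acid (2β,3β-O-isopropylidene, 19,20-lactone, 16-ene)
Conditions: NaClO2, NaH2PO4, 2-methyl-2-butene, t-BuOH/H2O, rt
Reagents that add atoms: sodium chlorite, [Na+].[O-]Cl=O
Why: Pinnick oxidation converts the aldehyde to the acid without epimerising C6, and the scavenger protects the exocyclic alkene from hypochlorous acid.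

Step 23
Reactants: 31 acid acetonide
Product: 32 CNP0332607.1 (2β,3β-dihydroxy 19,20-lactone 7-acid with the 16-ene)
Conditions: AcOH/H2O (4:1), 45 °C
Reagents that add atoms: none
Why: Mild acidic acetonide hydrolysis frees the diol under conditions that neither trigger the base-induced retro-aldol epimerisation of the 3β-hydroxy lactone nor isomerise the exocyclic alkene.

**Compound list**
1 | 3-[(tert-butyldimethylsilyl)oxy]propanal | O=CCCO[Si](C)(C)C(C)(C)C | starting material
2 | 2,2-dimethoxyacetaldehyde | O=CC(OC)OC | starting material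
3 | (E)-2-{[(tert-butyldimethylsilyl)oxy]methyl}-4,4-dimethoxybut-2-enal | O=C/C(CO[Si](C)(C)C(C)(C)C)=C/C(OC)OC | intermediate
4 | methyl 3-oxopent-4-enoate | C=CC(=O)CC(=O)OC | starting material
5 | methyl (2Z)-3-[(trimethylsilyl)oxy]penta-2,4-dienoate | C=C/C(O[Si](C)(C)C)=C/C(=O)OC | intermediate
6 | methyl 5-{[(tert-butyldimethylsilyl)oxy]methyl}-6-(dimethoxymethyl)-5-formyl-2-[(trimethylsilyl)oxy]cyclohex-2-ene-1-carboxylate (CH2OSi cis to CH(OMe)2; C1 epimers) | O=C[C@]1(CO[Si](C)(C)C(C)(C)C)CC=C(O[Si](C)(C)C)C(C(=O)OC)[C@H]1C(OC)OC | intermediate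
7 | methyl 3-{[(tert-butyldimethylsilyl)oxy]methyl}-2-(dimethoxymethyl)-3-formyl-6-oxocyclohexane-1-carboxylate (CH2OSi cis to CH(OMe)2; C1 epimers) | O=C[C@]1(CO[Si](C)(C)C(C)(C)C)CCC(=O)C(C(=O)OC)[C@H]1C(OC)OC | intermediate
8 | methyl 3-{[(tert-butyldimethylsilyl)oxy]methyl}-2-(dimethoxymethyl)-3-formyl-1-methyl-6-oxocyclohexane-1-carboxylate (CO2Me, CH(OMe)2, CH2OSi α; CH3, CHO β) | O=C[C@]1(CO[Si](C)(C)C(C)(C)C)CCC(=O)[C@@](C)(C(=O)OC)[C@H]1C(OC)OC | intermediate
9 | methyl 3-{[(tert-butyldimethylsilyl)oxy]methyl}-2-(dimethoxymethyl)-3-formyl-1-methyl-6-{[(trifluoromethyl)sulfonyl]oxy}cyclohex-5-ene-1-carboxylate | O=C[C@]1(CO[Si](C)(C)C(C)(C)C)CC=C(OS(=O)(=O)C(F)(F)F)[C@@](C)(C(=O)OC)[C@H]1C(OC)OC | intermediate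
10 | methyl 3-{[(tert-butyldimethylsilyl)oxy]methyl}-2-(dimethoxymethyl)-3-formyl-1-methylcyclohex-5-ene-1-carboxylate | O=C[C@]1(CO[Si](C)(C)C(C)(C)C)CC=C[C@@](C)(C(=O)OC)[C@H]1C(OC)OC | intermediate
11 | methyl 2-(dimethoxymethyl)-3-formyl-3-(hydroxymethyl)-1-methylcyclohex-5-ene-1-carboxylate | O=C[C@]1(CO)CC=C[C@@](C)(C(=O)OC)[C@H]1C(OC)OC | intermediate
12 | 9-(dimethoxymethyl)-1-methyl-2-oxo-3-oxabicyclo[3.3.1]non-7-ene-5-carbaldehyde (CH(OMe)2 syn to the lactone bridge) | O=C[C@@]12CC=C[C@@](C)(C(=O)OC1)[C@H]2C(OC)OC | intermediate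
13 | 9-(dimethoxymethyl)-7,8-dihydroxy-1-methyl-2-oxo-3-oxabicyclo[3.3.1]nonane-5-carbaldehyde (cis-diol anti to the lactone bridge) | O=C[C@@]12C[C@H](O)[C@H](O)[C@@](C)(C(=O)OC1)[C@H]2C(OC)OC | intermediate
14 | 9-(dimethoxymethyl)-7,8-(isopropylidenedioxy)-1-methyl-2-oxo-3-oxabicyclo[3.3.1]nonane-5-carbaldehyde | O=C[C@@]12C[C@@H]3OC(C)(C)O[C@@H]3[C@@](C)(C(=O)OC1)[C@H]2C(OC)OC | intermediate
15 | (2E)-3-[9-(dimethoxymethyl)-7,8-(isopropylidenedioxy)-1-methyl-2-oxo-3-oxabicyclo[3.3.1]non-5-yl]prop-2-enal | O=C/C=C/[C@@]12C[C@@H]3OC(C)(C)O[C@@H]3[C@@](C)(C(=O)OC1)[C@H]2C(OC)OC | intermediate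
16 | 9-(dimethoxymethyl)-7,8-(isopropylidenedioxy)-1-methyl-5-[(1E,3E)-4-(phenylsulfonyl)buta-1,3-dien-1-yl]-3-oxabicyclo[3.3.1]nonan-2-one | O=S(=O)(c4ccccc4)/C=C/C=C/[C@@]12C[C@@H]3OC(C)(C)O[C@@H]3[C@@](C)(C(=O)OC1)[C@H]2C(OC)OC | intermediate
17 | 7,8-(isopropylidenedioxy)-1-methyl-2-oxo-5-[(1E,3E)-4-(phenylsulfonyl)buta-1,3-dien-1-yl]-3-oxabicyclo[3.3.1]nonane-9-carbaldehyde | O=S(=O)(c4ccccc4)/C=C/C=C/[C@@]12C[C@@H]3OC(C)(C)O[C@@H]3[C@@](C)(C(=O)OC1)[C@H]2C=O | intermediate
18 | 3-bromobut-3-enoic acid | C=C(Br)CC(=O)O | starting material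
19 | 3-bromo-N-methoxy-N-methylbut-3-enamide | C=C(Br)CC(=O)N(C)OC | intermediate
20 | 4-hydroxy-4-{7,8-(isopropylidenedioxy)-1-methyl-2-oxo-5-[(1E,3E)-4-(phenylsulfonyl)buta-1,3-dien-1-yl]-3-oxabicyclo[3.3.1]non-9-yl}-N-methoxy-N-methyl-3-methylenebutanamide (carbinol epimers) | O=S(=O)(c4ccccc4)/C=C/C=C/[C@@]12C[C@@H]3OC(C)(C)O[C@@H]3[C@@](C)(C(=O)OC1)[C@H]2C(O)C(=C)CC(=O)N(C)OC | intermediate
21 | 4-{7,8-(isopropylidenedioxy)-1-methyl-2-oxo-5-[(1E,3E)-4-(phenylsulfonyl)buta-1,3-dien-1-yl]-3-oxabicyclo[3.3.1]non-9-yl}-N-methoxy-N-methyl-3-methylene-4-oxobutanamide (trienone) | O=S(=O)(c4ccccc4)/C=C/C=C/[C@@]12C[C@@H]3OC(C)(C)O[C@@H]3[C@@](C)(C(=O)OC1)[C@H]2C(=O)C(=C)CC(=O)N(C)OC | intermediate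
22 | cycloadduct: rings A, B, C; 19,20-lactone; 2β,3β-O-isopropylidene; 6-oxo; 11-ene; 13α-phenylsulfonyl; C8 β-CH2C(O)N(OMe)Me; 5β-H, 9β-H | CON(C)C(=O)C[C@]23C[C@@H](S(=O)(=O)c4ccccc4)C=C[C@H]2[C@]15COC(=O)[C@](C)([C@H]6OC(C)(C)O[C@H]6C1)[C@H]5C3=O | intermediate
23 | lithium alkoxide of the C16 N-methoxy-N-methyl hemiaminal formed on ring-D closure (13α-phenylsulfonyl, 11-ene, 6-oxo) | [Li+].[O-]C1(N(C)OC)C[C@]23C[C@@]1(S(=O)(=O)c4ccccc4)C=C[C@H]2[C@]15COC(=O)[C@](C)([C@H]6OC(C)(C)O[C@H]6C1)[C@H]5C3=O | intermediate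
24 | 6,16-dioxo-13α-phenylsulfonyl-17-nor 11-ene with rings A–D, 19,20-lactone and 2β,3β-O-isopropylidene | O=C1C[C@]23C[C@@]1(S(=O)(=O)c4ccccc4)C=C[C@H]2[C@]15COC(=O)[C@](C)([C@H]6OC(C)(C)O[C@H]6C1)[C@H]5C3=O | intermediate
25 | 11,12-dihydro derivative of 24 | O=C1C[C@]23C[C@@]1(S(=O)(=O)c4ccccc4)CC[C@H]2[C@]15COC(=O)[C@](C)([C@H]6OC(C)(C)O[C@H]6C1)[C@H]5C3=O | intermediate
26 | 6,16-dioxo-17-nor tetracycle (13-H; 19,20-lactone; 2β,3β-O-isopropylidene) | O=C1C[C@]23C[C@H]1CC[C@H]2[C@]15COC(=O)[C@](C)([C@H]6OC(C)(C)O[C@H]6C1)[C@H]5C3=O | intermediate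
27 | 16-methylene 6-ketone (19,20-lactone; 2β,3β-O-isopropylidene) | C=C1C[C@]23C[C@H]1CC[C@H]2[C@]15COC(=O)[C@](C)([C@H]6OC(C)(C)O[C@H]6C1)[C@H]5C3=O | intermediate
28 | spiro-oxirane at C6 (C7 β, O α) of the 16-ene | C=C1C[C@]23C[C@H]1CC[C@H]2[C@]15COC(=O)[C@](C)([C@H]6OC(C)(C)O[C@H]6C1)[C@H]5[C@]37CO7 | intermediate
29 | 6-epimeric 7-aldehyde (6α-formyl) | C=C1C[C@]23C[C@H]1CC[C@H]2[C@]15COC(=O)[C@](C)([C@H]6OC(C)(C)O[C@H]6C1)[C@H]5[C@H]3C=O | intermediate
30 | 7-aldehyde (6β-formyl; 19,20-lactone; 2β,3β-O-isopropylidene; 16-ene) | C=C1C[C@]23C[C@H]1CC[C@H]2[C@]15COC(=O)[C@](C)([C@H]6OC(C)(C)O[C@H]6C1)[C@H]5[C@@H]3C=O | intermediate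
31 | 7-carboxylic acid (19,20-lactone; 2β,3β-O-isopropylidene; 16-ene) | C=C1C[C@]23C[C@H]1CC[C@H]2[C@]15COC(=O)[C@](C)([C@H]6OC(C)(C)O[C@H]6C1)[C@H]5[C@@H]3C(=O)O | intermediate
32 | CNP0332607.1: 2β,3β-dihydroxy 19,20-lactone 7-carboxylic acid with the 16-ene (5β-H, 9β-H, 6β-CO2H) | C=C1C[C@]23C[C@H]1CC[C@H]2[C@]12COC(=O)[C@](C)([C@@H](O)[C@@H](O)C1)[C@H]2[C@@H]3C(=O)O | target

**Count and risks**
Total steps: 23. Longest linear sequence: 21 steps (1 to 32 through steps 1, 3–12 and 14–23; steps 2 and 13 prepare the partners 5 and 19).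

Step 3. The risk is weak enantiofacial discrimination on a hindered trisubstituted enal, or ionisation of the dimethyl acetal by the strongly Lewis-acidic catalyst. The fallback sets out from 3 and 5 and returns at 8. The cycloaddition is run thermally (toluene, 110 °C, then K2CO3/MeOH), which gives 7 together with its mirror image, the enantiomeric keto ester F2, through the enantiomeric silyl enol ether F1 alongside 6. Methylation as in step 4 gives 8 and the enantiomeric methyl keto ester F3. Condensation of the aldehyde with (1S,2S)-N,N'-dimethyl-1,2-diphenylethane-1,2-diamine gives the imidazolidine F4 from 8 and the diastereomeric imidazolidine F5 from F3, which are separated by chromatography. Hydrolysis of F4 with dilute aqueous acetic acid returns 8.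

Step 15. The risk is slow cycloaddition of the electron-poor dienyl sulfone, with polymerisation of the vinyl ketone or loss of endo selectivity at the temperature then needed. The fallback sets out from 15 and returns at 22, and makes the diene electron-rich instead. Horner–Wadsworth–Emmons reaction of 15 with diethyl [(phenylthio)methyl]phosphonate and n-BuLi gives the dienyl sulfide acetal F6. Acetal hydrolysis as in step 12 gives the dienyl sulfide aldehyde F7, and coupling with 19 as in step 14 gives the allylic alcohol F8. Oxidation as in step 15 gives the sulfide trienone F9, which should cyclise near room temperature to the cycloadduct sulfide F10. Oxidation at sulfur with H2O2 and (NH4)6Mo7O24 in EtOH then gives 22.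

Step 21. The risk is Lewis-acid-induced isomerisation of the exocyclic alkene, or skeletal migration instead of the hydride shift, during epoxide opening. The fallback sets out from 27 and returns at 30, and avoids both the epoxide and the Lewis acid. Wittig methoxymethylenation of 27 with Ph3P=CHOMe (from (methoxymethyl)triphenylphosphonium chloride and KN(SiMe3)2) gives the methyl enol ether F11. Hydrolysis with pyridinium p-toluenesulfonate in wet acetone gives the aldehyde as a mixture with 29, and equilibration with 1,8-diazabicyclo[5.4.0]undec-7-ene gives 30.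

Further compounds
F1 | step 3 | enantiomer of silyl enol ether cycloadduct 6 | O=C[C@@]1(CO[Si](C)(C)C(C)(C)C)CC=C(O[Si](C)(C)C)C(C(=O)OC)[C@@H]1C(OC)OC
F2 | step 3 | enantiomer of keto ester 7 | O=C[C@@]1(CO[Si](C)(C)C(C)(C)C)CCC(=O)C(C(=O)OC)[C@@H]1C(OC)OC
F3 | step 3 | enantiomer of methyl keto ester 8 | O=C[C@@]1(CO[Si](C)(C)C(C)(C)C)CCC(=O)[C@](C)(C(=O)OC)[C@@H]1C(OC)OC
F4 | step 3 | (4S,5S)-1,3-dimethyl-4,5-diphenylimidazolidine formed at the aldehyde carbon of 8 | CN1[C@@H](c2ccccc2)[C@H](c2ccccc2)N(C)C1[C@]1(CO[Si](C)(C)C(C)(C)C)CCC(=O)[C@@](C)(C(=O)OC)[C@H]1C(OC)OC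
F5 | step 3 | (4S,5S)-1,3-dimethyl-4,5-diphenylimidazolidine formed at the aldehyde carbon of F3 | CN1[C@@H](c2ccccc2)[C@H](c2ccccc2)N(C)C1[C@@]1(CO[Si](C)(C)C(C)(C)C)CCC(=O)[C@](C)(C(=O)OC)[C@@H]1C(OC)OC
F6 | step 15 | 9-(dimethoxymethyl)-7,8-(isopropylidenedioxy)-1-methyl-5-[(1E,3E)-4-(phenylthio)buta-1,3-dien-1-yl]-3-oxabicyclo[3.3.1]nonan-2-one | c4ccccc4S/C=C/C=C/[C@@]12C[C@@H]3OC(C)(C)O[C@@H]3[C@@](C)(C(=O)OC1)[C@H]2C(OC)OC
F7 | step 15 | 7,8-(isopropylidenedioxy)-1-methyl-2-oxo-5-[(1E,3E)-4-(phenylthio)buta-1,3-dien-1-yl]-3-oxabicyclo[3.3.1]nonane-9-carbaldehyde | c4ccccc4S/C=C/C=C/[C@@]12C[C@@H]3OC(C)(C)O[C@@H]3[C@@](C)(C(=O)OC1)[C@H]2C=O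
F8 | step 15 | phenylthio analogue of allylic alcohol 20 | c4ccccc4S/C=C/C=C/[C@@]12C[C@@H]3OC(C)(C)O[C@@H]3[C@@](C)(C(=O)OC1)[C@H]2C(O)C(=C)CC(=O)N(C)OC
F9 | step 15 | phenylthio analogue of trienone 21 | c4ccccc4S/C=C/C=C/[C@@]12C[C@@H]3OC(C)(C)O[C@@H]3[C@@](C)(C(=O)OC1)[C@H]2C(=O)C(=C)CC(=O)N(C)OC
F10 | step 15 | 13α-phenylthio analogue of cycloadduct 22 | CON(C)C(=O)C[C@]23C[C@@H](Sc4ccccc4)C=C[C@H]2[C@]15COC(=O)[C@](C)([C@H]6OC(C)(C)O[C@H]6C1)[C@H]5C3=O
F11 | step 21 | methyl enol ether at C6 (C6=CH–OMe) of the 16-ene | C=C1C[C@]23C[C@H]1CC[C@H]2[C@]15COC(=O)[C@](C)([C@H]6OC(C)(C)O[C@H]6C1)[C@H]5C3=COC
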